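**Retrosynthetic overview**
- The target ⇐ hydrolysis of its O-methyl ethyl ester, whose 13-membered ring is closed last by a carbonylative Stille coupling (tetronate C3–Sn + side-chain (Z)-vinyl iodide + CO).
- The spiro-tetronate cyclohexene ⇐ phosphine-catalysed [4+2] annulation of a γ-alkyl α-ethyl allenoate with 4-methoxy-5-methylidenefuranone (key step). The phosphonium-activated allenoate acts as a vinylogous enolonium (γ-umpolung), so the tetronate C5 carbanion bonds to the enoate γ-carbon; both ring bonds, the spiro centre and the three ring stereocentres form in one step.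
- Allenoate ⇐ ketene (from the acid chloride) + stabilised ylide; syn-dimethyl chain ⇐ two zirconium-catalysed carboaluminations (ZACA) of hept-6-en-1-ol; (Z)-vinyl iodide ⇐ Stork–Zhao olefination.
- Ring order: tetronate (bought, then methylenated) → cyclohexene with spiro centre → 13-membered carbocycle.

Assumption: the enol drawn in the target SMILES is one tautomer of the 3-acyl tetronic acid and forms on acidification; the zirconium catalyst, the chiral phosphine and the butanoate ylide are bought.

**Route**

Step 1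
Reactants: 1 hept-6-en-1-ol
Product: 2 tert-butyl(hept-6-en-1-yloxy)dimethylsilane
Conditions: TBSCl, imidazole, DMF, rt
Reagents that add atoms: tert-butyldimethylsilyl chloride CC(C)(C)[Si](C)(C)Cl
Why: Imidazole-promoted silylation of a primary alcohol, which shields the OH from Me3Al in the next two steps; no stereocentre.

Step 2
Reactants: 2 tert-butyl(hept-6-en-1-yloxy)dimethylsilane
Product: 5 tert-butyldimethyl{[(6R)-6-methylnon-8-en-1-yl]oxy}silane, via alkylalane 3 (not isolated), via alkylzinc triflate 4 (not isolated)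
Conditions: Me3Al, (−)-(NMI)2ZrCl2 (4 mol%), (MeAlO)n, CH2Cl2, 0 °C to rt; evaporate; Zn(OTf)2, DMF; CH2=CHBr, PdCl2(DPEphos) (3 mol%), iBu2AlH (6 mol%), 70 °C
Reagents that add atoms: trimethylaluminium C[Al](C)C; vinyl bromide C=CBr
Why: Negishi ZACA reaction (the catalyst enantiomer that gives R-configured 2-methylalkylalanes sets C6) followed by one-pot Al→Zn transmetalation and Negishi vinylation, which does not touch the new centre.

Step 3
Reactants: 5 tert-butyldimethyl{[(6R)-6-methylnon-8-en-1-yl]oxy}silane
Product: 7 (2R,4R)-9-[(tert-butyldimethylsilyl)oxy]-2,4-dimethylnonan-1-ol, via alkylalane 6 (not isolated)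
Conditions: Me3Al, (−)-(NMI)2ZrCl2 (4 mol%), (MeAlO)n, CH2Cl2, rt; then O2, 0 °C to rt; aqueous work-up; chromatography
Reagents that add atoms: trimethylaluminium C[Al](C)C; oxygen O=O
Why: Second ZACA with the same catalyst enantiomer sets C2 by catalyst control and gives the syn-2,4-dimethyl array (about 8:1, anti isomer removed by chromatography); O2 oxidises the C–Al bond to the primary alcohol.

Step 4
Reactants: 7 (2R,4R)-9-[(tert-butyldimethylsilyl)oxy]-2,4-dimethylnonan-1-ol
Product: 8 (2R,4R)-9-[(tert-butyldimethylsilyl)oxy]-2,4-dimethylnonanal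
Conditions: Dess–Martin periodinane, CH2Cl2, 0 °C to rt
Reagents that add atoms: none
Why: Dess–Martin oxidation is non-basic, so the α-methyl stereocentre is not epimerised; the aldehyde is used directly.

Step 5
Reactants: 8 (2R,4R)-9-[(tert-butyldimethylsilyl)oxy]-2,4-dimethylnonanal
Product: 9 tert-butyl{[(6R,8R,9Z)-10-iodo-6,8-dimethylundec-9-en-1-yl]oxy}dimethylsilane
Conditions: [Ph3PCH2CH3]I, n-BuLi, THF, rt; I2, −78 °C; NaN(SiMe3)2, −20 °C; then 8, −78 to −20 °C
Reagents that add atoms: ethyltriphenylphosphonium iodide CC[P+](c1ccccc1)(c1ccccc1)c1ccccc1.[I-]; iodine II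
Why: Stork–Zhao olefination (Wittig reaction of the α-iodo ylide) gives the (Z)-2-iodoalkene with iodine cis to the chain under kinetic low-temperature control, so the later C–C bond at this carbon inherits the (Z)-enone geometry of the target; the α-centre survives at low temperature.

Step 6
Reactants: 9 tert-butyl{[(6R,8R,9Z)-10-iodo-6,8-dimethylundec-9-en-1-yl]oxy}dimethylsilane
Product: 12 (6R,8R,9Z)-10-iodo-6,8-dimethylundec-9-enoic acid, via alcohol 10 (not isolated), via aldehyde 11 (not isolated)
Conditions: CrO3, H2SO4, acetone/H2O, 0 °C to rt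
Reagents that add atoms: water O
Why: Jones oxidation: aqueous acid removes the silyl ether and chromic acid takes the alcohol through the aldehyde hydrate to the acid in one flask; vinyl iodide and stereocentres are inert.

Step 7
Reactants: 12 (6R,8R,9Z)-10-iodo-6,8-dimethylundec-9-enoic acid; 13 ethyl 2-(triphenylphosphoranylidene)butanoate
Product: 16 ethyl (8R,10R,11Z)-2-ethyl-12-iodo-8,10-dimethyltrideca-2,3,11-trienoate (allene axis as a 1:1 mixture), via acid chloride 14 (not isolated), via ketene 15 (not isolated)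
Conditions: (COCl)2, DMF (cat.), CH2Cl2, 0 °C to rt; evaporate; 13, Et3N, CH2Cl2, 0 °C to rt
Reagents that add atoms: none
Why: Dehydrochlorination of the acid chloride gives the ketene, which undergoes a Wittig reaction with the stabilised ylide (standard synthesis of α-alkyl allenoates); the allene axis is erased in step 9, so its configuration is irrelevant.

Step 8
Reactants: 17 4-methoxyfuran-2(5H)-one (methyl tetronate)
Product: 21 4-methoxy-5-methylidenefuran-2(5H)-one, via lithium furanolate 18 (not isolated), via Mannich base 19 (not isolated), via ammonium iodide 20 (not isolated)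
Conditions: LiN(iPr)2, THF, −78 °C; Me2N=CH2 I (Eschenmoser's salt), −78 °C to rt; MeI, rt; aq. NaHCO3, rt; used freshly
Reagents that add atoms: N,N-dimethylmethyleneiminium iodide C=[N+](C)C.[I-]
Why: γ-Deprotonation gives the aromatic 2-oxyfuran anion, which undergoes a Mannich reaction at C5; N-methylation and E1cB elimination of trimethylamine give the exocyclic alkene.

Step 9
Reactants: 16 ethyl (8R,10R,11Z)-2-ethyl-12-iodo-8,10-dimethyltrideca-2,3,11-trienoate; 21 4-methoxy-5-methylidenefuran-2(5H)-one
Product: 22 ethyl (5S,6S,9S)-6-[(4R,6R,7Z)-8-iodo-4,6-dimethylnon-7-en-1-yl]-4-methoxy-9-methyl-2-oxo-1-oxaspiro[4.5]deca-3,7-diene-8-carboxylate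
Conditions: SITCP (chiral spirobiindane phenylphosphepine, 20 mol%), toluene, 40 °C, 21 (1.5 equiv) added over 6 h; chromatography
Reagents that add atoms: none
Why: Proposed new method: the phosphine adds to the allenoate and the phosphonium dienolate equilibrates to the vinylogous ylide, whose β′-carbon (the CH2 of the ethyl group) adds to the exocyclic CH2 of 21 (first bond, joining two normally electrophilic β-positions and setting C9 under catalyst control); the aromatic furanolate so formed is a tethered carbon pronucleophile that closes on the γ-carbon of the vinylphosphonium (γ-umpolung, the allenoate serving as a vinylogous enolonium equivalent; second bond, joining two normally nucleophilic carbons and setting C5 and C6), and β-elimination returns the phosphine and the conjugated ester. A chair-like closure with the methyl equatorial, the side chain trans to phosphorus (hence axial) and the lactone oxygen axial places methyl, side chain and tetronate C4 on one face as in the target. The closest known reaction types are the Kwon [4+2] annulation of α-alkyl allenoates with activated alkenes (triarylphosphine mode, including spiro-oxindole cases) and enantioselective phosphepine-catalysed γ-additions of carbon pronucleophiles to γ-alkyl allenoates. The γ-substituent disfavours initial γ-attack, which supports the required regiochemistry. The catalyst enantiomer is the one a model run shows to give 9S, and stereoisomers are diastereomers of the chiral chain and are separable.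

Step 10
Reactants: 22 ethyl (5S,6S,9S)-6-[(4R,6R,7Z)-8-iodo-4,6-dimethylnon-7-en-1-yl]-4-methoxy-9-methyl-2-oxo-1-oxaspiro[4.5]deca-3,7-diene-8-carboxylate
Product: 24 ethyl (5S,6S,9S)-6-[(4R,6R,7Z)-8-iodo-4,6-dimethylnon-7-en-1-yl]-4-methoxy-9-methyl-2-oxo-3-(trimethylstannyl)-1-oxaspiro[4.5]deca-3,7-diene-8-carboxylate, via 3-lithio tetronate 23 (not isolated)
Conditions: LiN(iPr)2 (1.2 equiv), THF, −78 °C, 20 min; Me3SnCl, −78 to −40 °C
Reagents that add atoms: trimethyltin chloride C[Sn](C)(C)Cl
Why: Vinylic C3 lithiation of 5,5-disubstituted 4-methoxyfuranones is fast at −78 °C (the only vinylic C–H flanked by the carbonyl and the OMe-bearing carbon) and is quenched by tin; the short low-temperature exposure should spare the ethyl enoate and the vinyl iodide, and no stereocentre is touched.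

Step 11
Reactants: 24 ethyl (5S,6S,9S)-6-[(4R,6R,7Z)-8-iodo-4,6-dimethylnon-7-en-1-yl]-4-methoxy-9-methyl-2-oxo-3-(trimethylstannyl)-1-oxaspiro[4.5]deca-3,7-diene-8-carboxylate
Product: 25 O-methyl ethyl ester of the target (13-membered carbocycle in which tetronate C3 is joined through a new ketone C=O to the former CI carbon, giving the (Z)-2-methylenone; other centres as in 22)
Conditions: Pd2(dba)3 (10 mol%), AsPh3 (40 mol%), CuI (20 mol%), CO (3 atm), DMF, 50 °C, 2 mM, syringe pump
Reagents that add atoms: carbon monoxide [C-]#[O+]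
Why: Intramolecular carbonylative Stille coupling: zerovalent palladium inserts into the vinyl iodide with retention, CO inserts, the stannyl tetronate transmetalates and reductive elimination closes the 13-membered ring as the (Z)-enone; CO pressure and high dilution suppress direct coupling and oligomers.

Step 12
Reactants: 25 O-methyl ethyl ester of the target
Product: 26 target
Conditions: LiOH (6 equiv), THF/MeOH/H2O, 40 °C; then 1 M HCl to pH 2
Reagents that add atoms: lithium hydroxide [Li+].[OH-]; water O
Why: Hydroxide cleaves the vinylogous methyl ester of the 3-acyl tetronate by addition–elimination at C4 and saponifies the ethyl ester; the resulting 3-acyl tetronate anion is inert to base, and acidification gives the enolised target with all stereocentres and the (Z)-alkene unchanged.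

**Compound list**
1 | hept-6-en-1-ol | C=CCCCCCO | starting material
2 | tert-butyl(hept-6-en-1-yloxy)dimethylsilane | C=CCCCCCO[Si](C)(C)C(C)(C)C | intermediate
3 | dimethyl[(2R)-7-(tert-butyldimethylsilyloxy)-2-methylheptyl]alane | C[Al](C)C[C@H](C)CCCCCO[Si](C)(C)C(C)(C)C | intermediate
4 | [(2R)-7-(tert-butyldimethylsilyloxy)-2-methylheptyl]zinc trifluoromethanesulfonate | FC(F)(F)S(=O)(=O)O[Zn]C[C@H](C)CCCCCO[Si](C)(C)C(C)(C)C | intermediate
5 | tert-butyldimethyl{[(6R)-6-methylnon-8-en-1-yl]oxy}silane | C=CC[C@H](C)CCCCCO[Si](C)(C)C(C)(C)C | intermediate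
6 | dimethyl[(2R,4R)-9-(tert-butyldimethylsilyloxy)-2,4-dimethylnonyl]alane | C[Al](C)C[C@H](C)C[C@H](C)CCCCCO[Si](C)(C)C(C)(C)C | intermediate
7 | (2R,4R)-9-[(tert-butyldimethylsilyl)oxy]-2,4-dimethylnonan-1-ol | OC[C@H](C)C[C@H](C)CCCCCO[Si](C)(C)C(C)(C)C | intermediate
8 | (2R,4R)-9-[(tert-butyldimethylsilyl)oxy]-2,4-dimethylnonanal | O=C[C@H](C)C[C@H](C)CCCCCO[Si](C)(C)C(C)(C)C | intermediate
9 | tert-butyl{[(6R,8R,9Z)-10-iodo-6,8-dimethylundec-9-en-1-yl]oxy}dimethylsilane | C/C(I)=C/[C@H](C)C[C@H](C)CCCCCO[Si](C)(C)C(C)(C)C | intermediate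
10 | (6R,8R,9Z)-10-iodo-6,8-dimethylundec-9-en-1-ol | C/C(I)=C/[C@H](C)C[C@H](C)CCCCCO | intermediate
11 | (6R,8R,9Z)-10-iodo-6,8-dimethylundec-9-enal | C/C(I)=C/[C@H](C)C[C@H](C)CCCCC=O | intermediate
12 | (6R,8R,9Z)-10-iodo-6,8-dimethylundec-9-enoic acid | C/C(I)=C/[C@H](C)C[C@H](C)CCCCC(=O)O | intermediate
13 | ethyl 2-(triphenylphosphoranylidene)butanoate | CCOC(=O)C(CC)=P(c1ccccc1)(c1ccccc1)c1ccccc1 | starting material
14 | (6R,8R,9Z)-10-iodo-6,8-dimethylundec-9-enoyl chloride | C/C(I)=C/[C@H](C)C[C@H](C)CCCCC(=O)Cl | intermediate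
15 | (6R,8R,9Z)-10-iodo-6,8-dimethylundeca-1,9-dien-1-one (ketene) | C/C(I)=C/[C@H](C)C[C@H](C)CCCC=C=O | intermediate
16 | ethyl (8R,10R,11Z)-2-ethyl-12-iodo-8,10-dimethyltrideca-2,3,11-trienoate (allene axis mixed) | C/C(I)=C/[C@H](C)C[C@H](C)CCCC=C=C(CC)C(=O)OCC | intermediate
17 | 4-methoxyfuran-2(5H)-one | COC1=CC(=O)OC1 | starting material
18 | lithium 4-methoxyfuran-2-olate | [Li+].[O-]c1cc(OC)co1 | intermediate
19 | 5-[(dimethylamino)methyl]-4-methoxyfuran-2(5H)-one (racemic) | CN(C)CC1OC(=O)C=C1OC | intermediate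
20 | [(3-methoxy-5-oxo-2,5-dihydrofuran-2-yl)methyl]trimethylammonium iodide (racemic) | C[N+](C)(C)CC1OC(=O)C=C1OC.[I-] | intermediate
21 | 4-methoxy-5-methylidenefuran-2(5H)-one | C=C1OC(=O)C=C1OC | intermediate
22 | ethyl (5S,6S,9S)-6-[(4R,6R,7Z)-8-iodo-4,6-dimethylnon-7-en-1-yl]-4-methoxy-9-methyl-2-oxo-1-oxaspiro[4.5]deca-3,7-diene-8-carboxylate | C/C(I)=C/[C@H](C)C[C@H](C)CCC[C@H]2C=C(C(=O)OCC)[C@@H](C)C[C@]23OC(=O)C=C3OC | intermediate
23 | 3-lithio derivative of 22 | C/C(I)=C/[C@H](C)C[C@H](C)CCC[C@H]2C=C(C(=O)OCC)[C@@H](C)C[C@]23OC(=O)C([Li])=C3OC | intermediate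
24 | ethyl (5S,6S,9S)-6-[(4R,6R,7Z)-8-iodo-4,6-dimethylnon-7-en-1-yl]-4-methoxy-9-methyl-2-oxo-3-(trimethylstannyl)-1-oxaspiro[4.5]deca-3,7-diene-8-carboxylate | C/C(I)=C/[C@H](C)C[C@H](C)CCC[C@H]2C=C(C(=O)OCC)[C@@H](C)C[C@]23OC(=O)C([Sn](C)(C)C)=C3OC | intermediate
25 | O-methyl ethyl ester of the target (13-membered (Z)-enone macrocycle) | C/C1=C/[C@H](C)C[C@H](C)CCC[C@H]2C=C(C(=O)OCC)[C@@H](C)C[C@]23OC(=O)C(C1=O)=C3OC | intermediate
26 | target | CC1=C/[C@H](C)C[C@H](C)CCC[C@H]2C=C(C(=O)O)[C@@H](C)C[C@]23OC(=O)\C(=C\1O)C3=O | target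

**Totals**
Total steps: 12. Longest linear sequence: 11 steps (steps 1–7, then 9–12; step 8 is the one-step side branch).

**Three steps most likely to fail**

Step 9 (phosphine-catalysed [4+2]). The risks are initial γ- instead of β′-attack, isomerisation of the allenoate, oligomerisation of 21, and incomplete catalyst control over three new centres. The fallback replaces the ionic annulation by a thermal Diels–Alder reaction. It sets out from 9: Bu4NF gives alcohol 10 and Dess–Martin oxidation gives aldehyde 11. Hydroalumination of ethyl but-2-ynoate (iBu2AlH, N-methylmorpholine N-oxide) and addition of the vinylalane to 11 gives ethyl (2Z,8R,10R,11Z)-2-ethylidene-3-hydroxy-12-iodo-8,10-dimethyltridec-11-enoate F1. Dehydration with the Burgess reagent gives the diene ethyl (2Z,3E,8R,10R,11Z)-2-ethylidene-12-iodo-8,10-dimethyltrideca-3,11-dienoate F2. Heating F2 with 21 (toluene, 110 °C, BHT) returns to the route at 22; the suprafacial cycloaddition fixes methyl and side chain cis, and the isomer with tetronate C4 endo is the one needed.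

Step 11 (carbonylative Stille macrocyclisation, together with the lithiation of step 10 that prepares it). The risks are slow transmetalation of the electron-poor stannane, direct coupling without CO, and base damage to the vinyl iodide in step 10. The fallback avoids tin and strong base and sets out from 22. Vilsmeier–Haack formylation (POCl3, DMF) at tetronate C3 gives ethyl (5S,6S,9S)-3-formyl-6-[(4R,6R,7Z)-8-iodo-4,6-dimethylnon-7-en-1-yl]-4-methoxy-9-methyl-2-oxo-1-oxaspiro[4.5]deca-3,7-diene-8-carboxylate F3. Intramolecular Nozaki–Hiyama–Kishi reaction (CrCl2, NiCl2 cat., DMSO/THF, 2 mM; zerovalent nickel inserts into the vinyl iodide with retention and the vinyl group passes to trivalent chromium) gives the macrocyclic allylic alcohol (carbinol analogue of 25) F4. Dess–Martin oxidation of F4 returns to the route at 25.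

Step 5 (Stork–Zhao olefination). The risks are modest yield and Z:E ratio and epimerisation of the α-methyl aldehyde. The fallback builds the iodoalkene stepwise and sets out from 8. CBr4/PPh3 gives tert-butyl{[(6R,8R)-10,10-dibromo-6,8-dimethyldec-9-en-1-yl]oxy}dimethylsilane F5. Trans-selective Negishi monomethylation (Me2Zn, PdCl2(DPEphos)) gives tert-butyl{[(6R,8R,9Z)-10-bromo-6,8-dimethylundec-9-en-1-yl]oxy}dimethylsilane F6. Bromine–lithium exchange (t-BuLi, −78 °C) and I2 quench with retention return to the route at 9.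

**Further compounds**
F1 | step 9 | ethyl (2Z,8R,10R,11Z)-2-ethylidene-3-hydroxy-12-iodo-8,10-dimethyltridec-11-enoate (C3 epimers) | C/C(I)=C/[C@H](C)C[C@H](C)CCCCC(O)/C(=C/C)C(=O)OCC
F2 | step 9 | ethyl (2Z,3E,8R,10R,11Z)-2-ethylidene-12-iodo-8,10-dimethyltrideca-3,11-dienoate | C/C(I)=C/[C@H](C)C[C@H](C)CCC/C=C/C(=C/C)C(=O)OCC
F3 | step 11 | ethyl (5S,6S,9S)-3-formyl-6-[(4R,6R,7Z)-8-iodo-4,6-dimethylnon-7-en-1-yl]-4-methoxy-9-methyl-2-oxo-1-oxaspiro[4.5]deca-3,7-diene-8-carboxylate | C/C(I)=C/[C@H](C)C[C@H](C)CCC[C@H]2C=C(C(=O)OCC)[C@@H](C)C[C@]23OC(=O)C(C=O)=C3OC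
F4 | step 11 | macrocyclic allylic alcohol, carbinol analogue of 25 (carbinol epimers) | C/C1=C/[C@H](C)C[C@H](C)CCC[C@H]2C=C(C(=O)OCC)[C@@H](C)C[C@]23OC(=O)C(C1O)=C3OC
F5 | step 5 | tert-butyl{[(6R,8R)-10,10-dibromo-6,8-dimethyldec-9-en-1-yl]oxy}dimethylsilane | BrC(Br)=C[C@H](C)C[C@H](C)CCCCCO[Si](C)(C)C(C)(C)C
F6 | step 5 | tert-butyl{[(6R,8R,9Z)-10-bromo-6,8-dimethylundec-9-en-1-yl]oxy}dimethylsilane | C/C(Br)=C/[C@H](C)C[C@H](C)CCCCCO[Si](C)(C)C(C)(C)C
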